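Lactone numbering: O1, C2(=O), C3 (arylidene carbon), C4 (stereocentre), C5 (OCH2). The retrosynthesis cuts, in order, the two phenol masks (MOM), the exocyclic C3=CH(aryl) double bond (aldol condensation), and the ring bond C3–C4.
Enabling feature: C4 is a CH lying 1,5 to C3 across C2(=O)–O1–C5 of the butyrolactone ring. Opened at C3–C4, it is the middle CH2 of a plain 3-arylpropyl ester with two enantiotopic hydrogens, so a carbene at C3 can close the ring and create the stereocentre by C–H insertion.
Forward: dihydroconiferyl alcohol (a complete C6–C3 unit) is masked, esterified and converted into its diazoacetate. The only new ring, the lactone, arises in step 4. The second aryl unit is joined at C3 by aldol addition and elimination, and both MOM groups fall last.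
Stereochemistry: C4 (R) comes from the chiral dirhodium carboxamidate catalyst alone and is not touched afterwards. The E geometry comes from an E1cB elimination that follows product stability.

Key step: step 4

Assumption: with 3-arylpropyl diazoacetates the (4R)-configured MPPIM catalyst is taken to deliver the (R)-lactone; both catalyst antipodes are accessible (from D- or L-asparagine), so a reversed sense would be met by the mirror-image catalyst with no other change.

Step 1
Reactants: 1 dihydroconiferyl alcohol, 4-(3-hydroxypropyl)-2-methoxyphenol
Product: 2 3-[3-methoxy-4-(methoxymethoxy)phenyl]propan-1-ol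
Conditions: MOMCl (1.1 equiv), K2CO3, acetone, 0 °C to rt
Reagents that add atoms: chloromethyl methyl ether, COCCl
Why: Williamson-type O-alkylation in which K2CO3 ionises only the far more acidic phenol, so the phenoxide captures MOMCl and the primary alcohol stays free for the ester; no stereocenter is formed.

Step 2
Reactants: 2 3-[3-methoxy-4-(methoxymethoxy)phenyl]propan-1-ol
Product: 3 3-[3-methoxy-4-(methoxymethoxy)phenyl]propyl bromoacetate
Conditions: BrCH2COBr, NaHCO3, MeCN, 0 °C
Reagents that add atoms: bromoacetyl bromide, BrCC(=O)Br
Why: Acylation of a primary alcohol by an acid bromide, with solid NaHCO3 taking up HBr so that the acid-labile MOM acetal survives.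

Step 3
Reactants: 3 3-[3-methoxy-4-(methoxymethoxy)phenyl]propyl bromoacetate
Product: 4 3-[3-methoxy-4-(methoxymethoxy)phenyl]propyl diazoacetate
Conditions: TsNHNHTs (2 equiv), DBU (5 equiv), THF, 0 °C
Reagents that add atoms: N,N'-bis(p-toluenesulfonyl)hydrazine, Cc1ccc(cc1)S(=O)(=O)NNS(=O)(=O)c1ccc(C)cc1
Why: N-alkylation of the ditosylhydrazine by the alpha-bromo ester, followed by two base-induced losses of sulfinate (Bamford–Stevens-type elimination), is an established one-flask conversion of bromoacetates into diazoacetates and leaves acetal and aryl ethers untouched.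

Step 4
Reactants: 4 3-[3-methoxy-4-(methoxymethoxy)phenyl]propyl diazoacetate
Product: 5 (4R)-4-[3-methoxy-4-(methoxymethoxy)benzyl]dihydrofuran-2(3H)-one
Conditions: Rh2(4R-MPPIM)4 = dirhodium tetrakis[methyl (4R)-2-oxo-1-(3-phenylpropanoyl)imidazolidine-4-carboxylate] (1 mol %), CH2Cl2, reflux, 4 added by syringe pump over about 10 h
Reagents that add atoms: none
Why: The diazo carbon of 4 binds to an axial site of the dirhodium core (divalent rhodium) and loses N2 to give an electrophilic rhodium carbene at the future C3, which inserts into a C–H bond of the central CH2 of the propyl chain through a concerted, asynchronous three-centre transition state, so that C3–C4 and C3–H form together and the catalyst is released. The closest known reaction type is this one itself, the enantioselective intramolecular carbene C–H insertion of primary alkyl diazoacetates under chiral dirhodium carboxamidate catalysis, which is established for 3-arylpropyl diazoacetates bearing alkoxy groups on the ring. The butyrolactone closes in the 1,5-insertion mode through a five-membered cyclic transition state made of C3, C2, O1, C5 and C4. C4 is the only new stereocenter and is under catalyst control: the ester groups and N-acyl arms of the four (4R)-imidazolidinone ligands leave open one orientation of the tethered chain over the carbene, so only one of the two enantiotopic hydrogens is presented and insertion proceeds with retention at carbon to the (R)-lactone. The step needs site selectivity against the O–CH2 group (four-membered beta-lactone), the benzylic CH2 (six-membered delta-lactone) and the electron-rich arene (cycloaddition or substitution), and chemoselectivity against carbene dimerisation; these are secured by the preference for the five-membered transition state, the deactivation of the O–CH2 hydrogens by the acyloxy group, the low electrophilicity of a carboxamidate-bound carbene and the slow addition of 4.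

Step 5
Reactants: 6 3-hydroxy-4,5-dimethoxybenzaldehyde
Product: 7 3,4-dimethoxy-5-(methoxymethoxy)benzaldehyde
Conditions: MOMCl, iPr2NEt, CH2Cl2, 0 °C to rt
Reagents that add atoms: chloromethyl methyl ether, COCCl
Why: Standard O-alkylation of a phenol by MOMCl with a hindered amine base, to which the aldehyde and the methyl ethers are inert.

Step 6
Reactants: 5 (4R)-4-[3-methoxy-4-(methoxymethoxy)benzyl]dihydrofuran-2(3H)-one; 7 3,4-dimethoxy-5-(methoxymethoxy)benzaldehyde
Product: 9 (3S,4R)-3-{[3,4-dimethoxy-5-(methoxymethoxy)phenyl](hydroxy)methyl}-4-[3-methoxy-4-(methoxymethoxy)benzyl]dihydrofuran-2(3H)-one (3,4-trans; carbinol epimers), via lithium enolate 8 (not isolated)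
Conditions: LiN(SiMe3)2, THF, −78 °C; then 7, −78 °C; AcOH quench
Reagents that add atoms: lithium bis(trimethylsilyl)amide, [Li+].C[Si](C)(C)[N-][Si](C)(C)C (supplies the lithium of 8)
Why: Aldol addition of a lactone lithium enolate to a non-enolisable aromatic aldehyde, which approaches C3 anti to the C4 benzyl group (3,4-trans) and gives the carbinol centre as a mixture; both new centres are erased in step 7, while C4 is not acidic and keeps its configuration.

Step 7
Reactants: 9 aldol adduct (3,4-trans; carbinol epimers)
Product: 11 (3E,4R)-3-[3,4-dimethoxy-5-(methoxymethoxy)benzylidene]-4-[3-methoxy-4-(methoxymethoxy)benzyl]dihydrofuran-2(3H)-one, via mesylate 10 (not isolated)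
Conditions: MsCl, Et3N, CH2Cl2, 0 °C; then DBU, 0 °C to rt
Reagents that add atoms: methanesulfonyl chloride, CS(=O)(=O)Cl (supplies the mesyl group of 10)
Why: Mesylation followed by E1cB elimination through the lactone enolate converts both carbinol epimers into the conjugated arylidene lactone, and the E isomer (aryl trans to the C2 carbonyl) is expected because the Z isomer would press the aryl ring against the carbonyl oxygen and out of conjugation; a short exposure to base leaves C4 untouched.

Step 8
Reactants: 11 (3E,4R)-bis-MOM arylidene lactone
Product: 12 (3E,4R)-3-(3-hydroxy-4,5-dimethoxybenzylidene)-4-(4-hydroxy-3-methoxybenzyl)dihydrofuran-2(3H)-one (target)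
Conditions: conc. aq HCl (cat.), MeOH, 45 °C
Reagents that add atoms: none
Why: Acid-catalysed acetal exchange removes both aryl MOM ethers and holds the formaldehyde unit as dimethoxymethane away from the electron-rich rings, while the methyl ethers, the conjugated lactone, the E alkene and C4 are stable to dilute acid.

Compound list
1 | dihydroconiferyl alcohol, 4-(3-hydroxypropyl)-2-methoxyphenol | COc1cc(CCCO)ccc1O | starting material
2 | 3-[3-methoxy-4-(methoxymethoxy)phenyl]propan-1-ol | COCOc1ccc(CCCO)cc1OC | intermediate
3 | 3-[3-methoxy-4-(methoxymethoxy)phenyl]propyl bromoacetate | COCOc1ccc(CCCOC(=O)CBr)cc1OC | intermediate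
4 | 3-[3-methoxy-4-(methoxymethoxy)phenyl]propyl diazoacetate | COCOc1ccc(CCCOC(=O)C=[N+]=[N-])cc1OC | intermediate
5 | (4R)-4-[3-methoxy-4-(methoxymethoxy)benzyl]dihydrofuran-2(3H)-one | COCOc1ccc(C[C@H]2COC(=O)C2)cc1OC | intermediate
6 | 3-hydroxy-4,5-dimethoxybenzaldehyde | COc1cc(C=O)cc(O)c1OC | starting material
7 | 3,4-dimethoxy-5-(methoxymethoxy)benzaldehyde | COCOc1cc(C=O)cc(OC)c1OC | intermediate
8 | lithium enolate of 5 (not isolated) | COCOc1ccc(C[C@H]2COC([O-])=C2)cc1OC.[Li+] | intermediate
9 | (3S,4R)-3-{[3,4-dimethoxy-5-(methoxymethoxy)phenyl](hydroxy)methyl}-4-[3-methoxy-4-(methoxymethoxy)benzyl]dihydrofuran-2(3H)-one, carbinol epimers | COCOc1ccc(C[C@H]2COC(=O)[C@@H]2C(O)c2cc(OCOC)c(OC)c(OC)c2)cc1OC | intermediate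
10 | methanesulfonate of 9 (not isolated) | COCOc1ccc(C[C@H]2COC(=O)[C@@H]2C(OS(C)(=O)=O)c2cc(OCOC)c(OC)c(OC)c2)cc1OC | intermediate
11 | (3E,4R)-3-[3,4-dimethoxy-5-(methoxymethoxy)benzylidene]-4-[3-methoxy-4-(methoxymethoxy)benzyl]dihydrofuran-2(3H)-one | COCOc1ccc(C[C@H]2COC(=O)/C2=C/c2cc(OCOC)c(OC)c(OC)c2)cc1OC | intermediate
12 | (3E,4R)-3-(3-hydroxy-4,5-dimethoxybenzylidene)-4-(4-hydroxy-3-methoxybenzyl)dihydrofuran-2(3H)-one | COc1cc(C[C@H]2COC(=O)/C2=C/c2cc(O)c(OC)c(OC)c2)ccc1O | target

Total step count: 8. Longest linear sequence: 7 (steps 1, 2, 3, 4, 6, 7, 8, from compound 1).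

Steps most likely to fail

Step 4. The carbene may be diverted into dimerisation, attack on the electron-rich ring or insertion at the benzylic position, or the two enantiotopic hydrogens may be told apart insufficiently. The fallback runs from 2 back to 5: the stereocentre is set by auxiliary-controlled enolate alkylation and the ring is closed at oxygen instead. Alcohol 2 is oxidised (TEMPO, PhI(OAc)2, MeCN–H2O) to the propanoic acid F1. This acid is coupled through its mixed pivalic anhydride (PivCl, Et3N, LiCl, THF) with (S)-4-benzyl-1,3-oxazolidin-2-one to the imide F2. The sodium enolate (NaN(SiMe3)2, THF, −78 °C) is alkylated by tert-butyl bromoacetate on the face away from the auxiliary benzyl group to give the succinate F3. LiBH4 removes the auxiliary reductively to give the hydroxy ester F4, and catalytic NaH in THF closes F4 to 5.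

Step 7. The elimination may show incomplete E selectivity, or base may deprotonate C4 of the product and move the double bond into the ring, which would erase the stereocentre. The fallback runs from 5 back to 11 and bypasses 9: a Horner–Wadsworth–Emmons olefination replaces aldol addition and elimination. The enolate of 5 (LiN(iPr)2, THF, −78 °C) is O-phosphorylated by diethyl chlorophosphate to the enol phosphate F5. A second equivalent of LiN(iPr)2 induces the 1,3 oxygen-to-carbon phosphorus shift to the alpha-phosphono lactone F6. Treatment of F6 with NaH and aldehyde 7 in THF at 0 °C should give 11 directly, with the E preference usual for alpha-phosphono butyrolactones and aromatic aldehydes.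

Step 3. Liberated sulfinate may displace the bromide, or the diazo ester may decompose in the strongly basic medium before work-up. The fallback runs from 2 back to 4 and bypasses 3: Regitz diazo transfer with deacylation. Alcohol 2 is heated with 2,2,6-trimethyl-4H-1,3-dioxin-4-one in toluene to give the acetoacetate F7. p-Acetamidobenzenesulfonyl azide and Et3N in MeCN give the diazoacetoacetate F8. Aqueous LiOH in THF then removes the acetyl group to give 4.

Further compounds
F1 | step 4 | 3-[3-methoxy-4-(methoxymethoxy)phenyl]propanoic acid | COCOc1ccc(CCC(=O)O)cc1OC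
F2 | step 4 | (4S)-4-benzyl-3-{3-[3-methoxy-4-(methoxymethoxy)phenyl]propanoyl}-1,3-oxazolidin-2-one | COCOc1ccc(CCC(=O)N2C(=O)OC[C@@H]2Cc2ccccc2)cc1OC
F3 | step 4 | tert-butyl (3R)-4-[(4S)-4-benzyl-2-oxo-1,3-oxazolidin-3-yl]-3-[3-methoxy-4-(methoxymethoxy)benzyl]-4-oxobutanoate | COCOc1ccc(C[C@H](CC(=O)OC(C)(C)C)C(=O)N2C(=O)OC[C@@H]2Cc2ccccc2)cc1OC
F4 | step 4 | tert-butyl (3R)-4-hydroxy-3-[3-methoxy-4-(methoxymethoxy)benzyl]butanoate | COCOc1ccc(C[C@H](CC(=O)OC(C)(C)C)CO)cc1OC
F5 | step 7 | diethyl (3R)-3-[3-methoxy-4-(methoxymethoxy)benzyl]-2,3-dihydrofuran-5-yl phosphate | COCOc1ccc(C[C@H]2COC(OP(=O)(OCC)OCC)=C2)cc1OC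
F6 | step 7 | diethyl {(4S)-4-[3-methoxy-4-(methoxymethoxy)benzyl]-2-oxotetrahydrofuran-3-yl}phosphonate, C3 epimers (same spatial arrangement at C4 as in 5; the descriptor changes because phosphorus raises the rank of C3) | COCOc1ccc(C[C@H]2COC(=O)C2P(=O)(OCC)OCC)cc1OC
F7 | step 3 | 3-[3-methoxy-4-(methoxymethoxy)phenyl]propyl 3-oxobutanoate | COCOc1ccc(CCCOC(=O)CC(C)=O)cc1OC
F8 | step 3 | 3-[3-methoxy-4-(methoxymethoxy)phenyl]propyl 2-diazo-3-oxobutanoate | COCOc1ccc(CCCOC(=O)C(=[N+]=[N-])C(C)=O)cc1OC
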